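## Retrosynthetic overview

1. Numbering: C1 bridgehead carbinol, C2 CH2, C3 C–N, C4 and C6 carbinols, C5 bridgehead CH, C7–C8 oxirane, C9 ketone. Feature: if the C7–C8 oxirane and the C2–C3 (H, N) pair are both read as C=C, the rings C1–C2–C3–C4–C5–C9 and C1–C8–C7–C6–C5–C9 become mirror images. The result is a meso bicyclo[3.3.1]nona-2,7-diene-4,6-diol with its plane through C1, C9 and C5.
2. Endgame disconnections: the amide N–C(O) bond (decenoic acid), then C3–N (5-exo addition of a carbamate N-radical tethered to the C4 oxygen, hence cis).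
3. Key disconnection: both C–O bonds of the C7–C8 oxirane, made by a chiral vanadium–bishydroxamate epoxidation that picks one of the two enantiotopic allylic alcohol units of the meso diol.
4. Meso diol: C4–C5 and C5–C6 come from a double intramolecular aldol addition of (2Z,5Z)-4-acetyl-4-silyloxyhepta-2,5-dienedial, itself built from a pyruvate ketal ester and two propargyl ether acetylides.
5. Ring order: carbocycle C1–C2–C3–C4–C5–C9, carbocycle C1–C8–C7–C6–C5–C9 (same flask), oxirane, temporary oxazolidinone (opened again).

Key step: step 8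

Assumption 1: the ligand enantiomer that gives the sense of induction shown is chosen by trial. This sense cannot be predicted with certainty for this bicyclic diol, and both enantiomers of the ligand are equally available.

Assumption 2: 4-methoxybenzyl propargyl ether is taken as a catalogue compound. Otherwise it is one Williamson step from propargyl bromide and 4-methoxybenzyl alcohol.

## Route

Step 1
Reactants: 1 methyl 2,2-dimethoxypropanoate; 2 4-methoxybenzyl propargyl ether (2.3 equiv)
Product: 5 4-(1,1-dimethoxyethyl)-1,7-bis[(4-methoxybenzyl)oxy]hepta-2,5-diyn-4-ol, via lithium 3-[(4-methoxybenzyl)oxy]prop-1-yn-1-ide 3 (not isolated), via 2,2-dimethoxy-6-[(4-methoxybenzyl)oxy]hex-4-yn-3-one 4 (not isolated)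
Conditions: 2, n-BuLi, THF, −78 °C; then 1, −78 → 0 °C; H2O
Reagents that add atoms: n-butyllithium, [Li]CCCC (lithium, held only by intermediate 3)
Why: Double 1,2-addition of a lithium acetylide to an ester: addition–elimination gives ynone 4, which is more electrophilic than 1 and takes the second acetylide at the carbonyl carbon, while the ketal and the PMB ethers are inert to the acetylide at low temperature.

Step 2
Reactants: 5 bis-alkynyl carbinol
Product: 6 triethylsilyl ether of 5
Conditions: TESOTf, 2,6-lutidine, CH2Cl2, −78 → 0 °C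
Reagents that add atoms: triethylsilyl trifluoromethanesulfonate, CC[Si](CC)(CC)OS(=O)(=O)C(F)(F)F
Why: Silyl triflate/hindered-pyridine O-silylation is strong enough for a tertiary carbinol whose two slim alkynyl arms leave the oxygen open, and it leaves the ketal alone because the three electron-withdrawing groups on the neighbouring carbon disfavour its ionisation.

Step 3
Reactants: 6 bis-alkyne
Product: 7 (2Z,5Z)-4-(1,1-dimethoxyethyl)-1,7-bis[(4-methoxybenzyl)oxy]-4-(triethylsilyloxy)hepta-2,5-diene
Conditions: H2 (1 atm), Lindlar catalyst, quinoline, EtOAc, rt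
Reagents that add atoms: none
Why: Lindlar semihydrogenation: syn addition of H2 on lead- and quinoline-poisoned palladium should stop at the two (Z)-alkenes, and benzyl-type ethers, ketal and silyl ether are not reduced under these conditions.

Step 4
Reactants: 7 (Z,Z)-diene ketal
Product: 8 (4Z)-6-[(4-methoxybenzyl)oxy]-3-{(1Z)-3-[(4-methoxybenzyl)oxy]prop-1-en-1-yl}-3-(triethylsilyloxy)hex-4-en-2-one
Conditions: p-TsOH·H2O (5 mol %), acetone/H2O 10:1, 0 °C → rt; NaHCO3 quench at full conversion
Reagents that add atoms: water, O
Why: Acid-catalysed ketal hydrolysis is placed here on purpose: with vinyl instead of alkynyl neighbours the oxocarbenium ion should form fast enough to outrun cleavage of the hindered, electron-poor tertiary TES ether, and with both primary oxygens still blocked as acid-stable PMB ethers no (Z)-allylic hydroxyl can trap that cation as a cyclic or bicyclic ketal.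

Step 5
Reactants: 8 bis-PMB ether ketone
Product: 9 (4Z)-6-hydroxy-3-[(1Z)-3-hydroxyprop-1-en-1-yl]-3-(triethylsilyloxy)hex-4-en-2-one
Conditions: DDQ (2.4 equiv), CH2Cl2/pH 7 phosphate buffer 10:1, 0 °C → rt; carried on without chromatography on acidic silica
Reagents that add atoms: none
Why: Oxidative PMB-ether cleavage (benzylic hydride abstraction by DDQ, then hydrolysis of the oxocarbenium ion) runs at neutral pH, so that 9, which should sit largely as its six-membered hemiketal, cannot lose water to the bicyclic ketal, and the TES ether and the (Z)-alkenes are untouched.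

Step 6
Reactants: 9 keto diol
Product: 10 (2Z,5Z)-4-acetyl-4-(triethylsilyloxy)hepta-2,5-dienedial
Conditions: TEMPO (20 mol %), PhI(OAc)2 (2.4 equiv), CH2Cl2, rt
Reagents that add atoms: none
Why: TEMPO/PhI(OAc)2 oxidation of primary allylic alcohols stops at the aldehyde and is known to keep (Z)-enal geometry; here there is no γ-hydrogen for dienol-type isomerisation, and the hemiketal form drains through the open hydroxy ketone.

Step 7
Reactants: 10 bis-(Z)-enal methyl ketone
Product: 12 meso-4-exo,6-exo-dihydroxy-1-(triethylsilyloxy)bicyclo[3.3.1]nona-2,7-dien-9-one, via rac-5-hydroxy-2-[(Z)-3-oxoprop-1-en-1-yl]-2-(triethylsilyloxy)cyclohex-3-en-1-one (OH cis to OTES) 11 (not isolated)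
Conditions: MgBr2·OEt2 (3 equiv), i-Pr2NEt (3 equiv), CH2Cl2 (0.01 M), −20 °C → rt; aq. NH4Cl
Reagents that add atoms: none
Why: Mg(II)/tertiary-amine soft enolisation makes the only possible enolate (C5, the methyl carbon), which closes ring C1–C2–C3–C4–C5–C9 on one (Z)-enal and, after re-enolisation at C5, ring C1–C8–C7–C6–C5–C9 on the other by intramolecular aldol addition; each new carbinol oxygen should end exo (pseudo-axial, gauche to C9) because the aldehyde oxygen is held by the magnesium on the C9 enolate oxygen in a closed Zimmerman–Traxler-type transition state and because the reversible aldol drains the endo epimers, whose C–O bond is nearly eclipsed with the other C5–C bond, and once bicyclic the product can no longer dehydrate since C5–H lies in the nodal plane of the C9 carbonyl (Bredt's rule).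

Step 8
Reactants: 12 meso diene-diol
Product: 13 enantioenriched 7,8-exo-epoxide: 4-exo,6-exo-dihydroxy-7,8-exo-epoxy-1-(triethylsilyloxy)bicyclo[3.3.1]non-2-en-9-one
Conditions: VO(Oi-Pr)3 (2 mol %), trans-N,N′-dihydroxy-N,N′-bis(diphenylacetyl)cyclohexane-1,2-diamine (4 mol %; ligand enantiomer chosen to give 13), aq. t-BuOOH (1.1 equiv), toluene, 0 °C
Reagents that add atoms: tert-butyl hydroperoxide, CC(C)(C)OO
Why: Ligand exchange places one of the two enantiotopic C–OH groups of 12 and tert-butyl peroxide on the chiral V(V)–bishydroxamate centre, and the bound peroxide oxygen is passed in one concerted step to the adjacent cis C7=C8 bond; the closest known reaction type is the vanadium/bishydroxamic acid asymmetric epoxidation of allylic alcohols, which has been used to desymmetrise meso secondary allylic alcohols. The oxirane, the only ring closed, forms by suprafacial [2+1] oxygen-atom transfer, so both C–O bonds are made on the same face. C7 and C8 are set relative to C6 by the metal tether: the locked pseudo-axial exo hydroxyl, the geometry that vanadium prefers in cyclohexenols, can only reach the exo face, which is also the open convex face, so the epoxide is syn to C6–OH. The absolute sense, and with it the configuration of C1, C4, C5 and C6, which were paired by the mirror plane in 12, is set by the ligand, whose pocket makes the alkoxide of one allylic alcohol unit react faster than its mirror-image partner. The step needs enantiotopic-group selectivity and mono- over bis-epoxidation: the first comes from the catalyst, the second from limiting peroxide, and the slower second epoxidation consumes mainly the minor enantiomer as the achiral bis-epoxide and so should raise the enantiomeric purity. The ketone, the silyl ether and the C2=C3 alkene of the slower unit are not attacked by V/t-BuOOH.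

Step 9
Reactants: 13 epoxy diol
Product: 14 C4,C6-bis[N-(4-methoxyphenyl)carbamate] of 13
Conditions: 4-MeOC6H4NCO (2.5 equiv), Bu2Sn(O2CC11H23)2 (5 mol %), CH2Cl2, rt → 40 °C
Reagents that add atoms: 4-methoxyphenyl isocyanate, COc1ccc(N=C=O)cc1
Why: Tin-catalysed urethane formation (alcohol plus aryl isocyanate) is neutral, so the β-hydroxy ketone sees no base, and both hydroxyls are carbamoylated on purpose because the allylic C4–OH and the epoxy C6–OH cannot be told apart reliably; no stereocentre is touched.

Step 10
Reactants: 14 bis-carbamate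
Product: 15 cis-fused C3-N/C4-O N-(4-methoxyphenyl)oxazolidinone (C3–N exo, C2 now CH2), C6 carbamate unchanged
Conditions: [Ir(dF(CF3)ppy)2(bpy)]PF6 (2 mol %), Bu4N[(BuO)2PO2] (20 mol %), PhSH (30 mol %), CH2Cl2, blue LEDs, rt
Reagents that add atoms: none
Why: Photocatalytic proton-coupled electron-transfer hydroamidation of N-aryl carbamates: excited Ir(III) and phosphate remove e−/H+ from N–H, the C4-tethered N-radical adds 5-exo-trig to C3 on the exo face fixed by the C4–O tether (cis-fused ring, sets C3), the thiol gives H to the C2 radical faster than a 1,2-acyl shift can occur, and the C6 N-radical, which has no alkene within reach and cannot open the cis epoxide, simply returns to N–H.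

Step 11
Reactants: 15 oxazolidinone with C6 N–H carbamate
Product: 18 C6 alcohol (N-aryl oxazolidinone, TES ether and epoxide kept), via C6 N-Boc-N-(4-methoxyphenyl)carbamate 16 (not isolated), via C6 methyl carbonate 17 (not isolated)
Conditions: Boc2O (1.5 equiv), DMAP (0.2 equiv), MeCN, rt; then MeOH, K2CO3 (0.5 equiv), 0 °C → rt
Reagents that add atoms: di-tert-butyl dicarbonate, CC(C)(C)OC(=O)OC(=O)OC(C)(C)C (held only by 16); methanol, CO (held only by 17)
Why: Acyl activation and solvolysis of a carbamate: N-tert-butoxycarbonylation of the only N–H carbamate gives an imidodicarbonate whose less hindered carbonyl is attacked by methoxide with loss of the stabilised Boc-anilide anion, and methyl carbonate 17 is transesterified to dimethyl carbonate, so O6 is freed under weak base at or below room temperature instead of hot hydroxide, which would risk retro-aldol opening at C5 and loss of the silyl ether.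

Step 12
Reactants: 18 N-(4-methoxyphenyl)oxazolidinone
Product: 19 N–H oxazolidinone
Conditions: (NH4)2Ce(NO3)6 (3.5 equiv), MeCN/H2O 3:1, 0 °C, short contact
Reagents that add atoms: none
Why: Ceric ammonium nitrate N-dearylation: two-electron oxidation of the p-anisyl group to the quinone iminium ion and hydrolysis release the N–H oxazolidinone, a standard operation on N-PMP lactams and oxazolidinones that leaves the secondary alcohol, ketone and epoxide alone and that the hindered, electron-poor bridgehead TES ether should survive at 0 °C.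

Step 13
Reactants: 19 N–H oxazolidinone
Product: 22 C3 NHBoc, free C4–OH, C6 O-Boc carbonate, C1 OTES, via N-Boc oxazolidinone C6 O-Boc carbonate 20 (not isolated), via ring-opened C4 methyl carbonate 21 (not isolated)
Conditions: Boc2O (3 equiv), DMAP (0.3 equiv), MeCN, rt; then MeOH, Cs2CO3 (0.3 equiv), rt
Reagents that add atoms: di-tert-butyl dicarbonate, CC(C)(C)OC(=O)OC(=O)OC(C)(C)C; methanol, CO (held only by 21)
Why: N-Boc activation followed by carbonate-catalysed methanolysis is the mild way to open an oxazolidinone: methoxide attacks the unhindered ring carbonyl, the Boc-stabilised nitrogen leaves, methyl carbonate 21 is transesterified away, the bulky tert-butyl carbonate on O6 is left, and C3 and C4 keep their configuration because only acyl C–O/C–N bonds are broken.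

Step 14
Reactants: 22 protected amino alcohol
Product: 23 trifluoroacetate salt of the free amino triol (3-exo-amino-1,4-exo,6-exo-trihydroxy-7,8-exo-epoxybicyclo[3.3.1]nonan-9-one)
Conditions: TFA/CH2Cl2/H2O 10:10:1, 0 °C → rt; evaporate
Reagents that add atoms: trifluoroacetic acid, OC(=O)C(F)(F)F (counter-ion of 23)
Why: Acidolysis removes the N-Boc, O-Boc and TES groups in one operation, while the oxirane should hold because both its carbons carry electron-withdrawing oxygenated neighbours, its rear (endo) face is shielded, and every neighbouring oxygen (O1, O6) is cis to it and so cannot open it from behind.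

Step 15
Reactants: 23 ammonium trifluoroacetate; 24 (E)-dec-2-enoic acid
Product: 26 target, via benzotriazol-1-yl (E)-dec-2-enoate 25 (not isolated)
Conditions: 24, EDC·HCl, HOBt, DMF, 0 °C; then 23, i-Pr2NEt, 0 °C → rt
Reagents that add atoms: 1-hydroxybenzotriazole, On1nnc2ccccc12 (held only by 25)
Why: Carbodiimide/HOBt amide coupling: the primary amine is far more nucleophilic than the secondary and tertiary hydroxyls toward the active ester in the absence of an acyl-transfer catalyst, and the (E)-enoate geometry and all ring stereocentres are untouched.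

## Compound list

1 | methyl 2,2-dimethoxypropanoate | COC(=O)C(C)(OC)OC | starting material
2 | 4-methoxybenzyl propargyl ether | C#CCOCc1ccc(OC)cc1 | starting material
3 | lithium 3-[(4-methoxybenzyl)oxy]prop-1-yn-1-ide | [Li]C#CCOCc1ccc(OC)cc1 | intermediate
4 | 2,2-dimethoxy-6-[(4-methoxybenzyl)oxy]hex-4-yn-3-one | CC(OC)(OC)C(=O)C#CCOCc1ccc(OC)cc1 | intermediate
5 | 4-(1,1-dimethoxyethyl)-1,7-bis[(4-methoxybenzyl)oxy]hepta-2,5-diyn-4-ol | CC(OC)(OC)C(O)(C#CCOCc1ccc(OC)cc1)C#CCOCc1ccc(OC)cc1 | intermediate
6 | triethylsilyl ether of 5 | CC(OC)(OC)C(O[Si](CC)(CC)CC)(C#CCOCc1ccc(OC)cc1)C#CCOCc1ccc(OC)cc1 | intermediate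
7 | (2Z,5Z)-diene ketal | CC(OC)(OC)C(O[Si](CC)(CC)CC)(/C=C\COCc1ccc(OC)cc1)/C=C\COCc1ccc(OC)cc1 | intermediate
8 | (Z,Z)-bis-PMB ether methyl ketone | CC(=O)C(O[Si](CC)(CC)CC)(/C=C\COCc1ccc(OC)cc1)/C=C\COCc1ccc(OC)cc1 | intermediate
9 | (Z,Z)-keto diol (open form of the hemiketal) | CC(=O)C(O[Si](CC)(CC)CC)(/C=C\CO)/C=C\CO | intermediate
10 | (2Z,5Z)-4-acetyl-4-(triethylsilyloxy)hepta-2,5-dienedial | CC(=O)C(O[Si](CC)(CC)CC)(/C=C\C=O)/C=C\C=O | intermediate
11 | monocyclic aldol, racemic, one enantiomer drawn, OH cis to OTES | C1=C[C@](O[Si](CC)(CC)CC)(/C=C\C=O)C(=O)C[C@H]1O | intermediate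
12 | meso-4-exo,6-exo-dihydroxy-1-(triethylsilyloxy)bicyclo[3.3.1]nona-2,7-dien-9-one | C1=C[C@@]2(O[Si](CC)(CC)CC)C(=O)[C@H]([C@H](O)C=C2)[C@H]1O | intermediate
13 | 7,8-exo-mono-epoxide of 12, single enantiomer | C1=C[C@@]2(O[Si](CC)(CC)CC)C(=O)[C@H]([C@H](O)[C@@H]3O[C@@H]32)[C@H]1O | intermediate
14 | C4,C6-bis[N-(4-methoxyphenyl)carbamate] | C1=C[C@@]2(O[Si](CC)(CC)CC)C(=O)[C@H]([C@H](OC(=O)Nc4ccc(OC)cc4)[C@@H]3O[C@@H]32)[C@H]1OC(=O)Nc1ccc(OC)cc1 | intermediate
15 | cis C3/C4 N-PMP oxazolidinone, C6 N-PMP carbamate | O=C1N(c2ccc(OC)cc2)[C@H]3C[C@@]4(O[Si](CC)(CC)CC)C(=O)[C@H]([C@H](OC(=O)Nc2ccc(OC)cc2)[C@@H]5O[C@@H]54)[C@H]3O1 | intermediate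
16 | C6 N-Boc-N-PMP carbamate | O=C1N(c2ccc(OC)cc2)[C@H]3C[C@@]4(O[Si](CC)(CC)CC)C(=O)[C@H]([C@H](OC(=O)N(C(=O)OC(C)(C)C)c2ccc(OC)cc2)[C@@H]5O[C@@H]54)[C@H]3O1 | intermediate
17 | C6 methyl carbonate | O=C1N(c2ccc(OC)cc2)[C@H]3C[C@@]4(O[Si](CC)(CC)CC)C(=O)[C@H]([C@H](OC(=O)OC)[C@@H]5O[C@@H]54)[C@H]3O1 | intermediate
18 | N-PMP oxazolidinone, free C6–OH | O=C1N(c2ccc(OC)cc2)[C@H]3C[C@@]4(O[Si](CC)(CC)CC)C(=O)[C@H]([C@H](O)[C@@H]5O[C@@H]54)[C@H]3O1 | intermediate
19 | N–H oxazolidinone, free C6–OH | O=C1N[C@H]3C[C@@]4(O[Si](CC)(CC)CC)C(=O)[C@H]([C@H](O)[C@@H]5O[C@@H]54)[C@H]3O1 | intermediate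
20 | N-Boc oxazolidinone, C6 O-Boc carbonate | O=C1N(C(=O)OC(C)(C)C)[C@H]3C[C@@]4(O[Si](CC)(CC)CC)C(=O)[C@H]([C@H](OC(=O)OC(C)(C)C)[C@@H]5O[C@@H]54)[C@H]3O1 | intermediate
21 | C3 NHBoc, C4 methyl carbonate, C6 O-Boc | CC(C)(C)OC(=O)N[C@H]1C[C@@]2(O[Si](CC)(CC)CC)C(=O)[C@H]([C@H](OC(=O)OC(C)(C)C)[C@@H]3O[C@@H]32)[C@H]1OC(=O)OC | intermediate
22 | C3 NHBoc, C4–OH, C6 O-Boc, C1 OTES | CC(C)(C)OC(=O)N[C@H]1C[C@@]2(O[Si](CC)(CC)CC)C(=O)[C@H]([C@H](OC(=O)OC(C)(C)C)[C@@H]3O[C@@H]32)[C@H]1O | intermediate
23 | amino triol trifluoroacetate | N[C@H]1C[C@@]2(O)C(=O)[C@H]([C@H](O)[C@@H]3O[C@@H]32)[C@H]1O.OC(=O)C(F)(F)F | intermediate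
24 | (E)-dec-2-enoic acid | CCCCCCC/C=C/C(=O)O | starting material
25 | benzotriazol-1-yl (E)-dec-2-enoate | CCCCCCC/C=C/C(=O)On1nnc2ccccc12 | intermediate
26 | target | CCCCCCC/C=C/C(=O)N[C@H]1C[C@@]2(O)C(=O)[C@H]([C@H](O)[C@@H]3O[C@@H]32)[C@H]1O | target

## Step count and risks

Total step count: 15. Longest linear sequence: 15 (from 1 or 2 to 26; 24 enters in the last step).

Steps most likely to fail:

**Step 8.** What may go wrong:
- weak discrimination between the two enantiotopic allylic alcohol units of a rigid, hindered bicycle
- competing vanadium-mediated oxidation of an allylic carbinol to the enone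
- run-on to the bis-epoxide

The fallback sets out from 12 and moves the enantio-determining event from oxygen transfer to acyl transfer.
- A chiral isothiourea acyl-transfer catalyst (benzotetramisole, either enantiomer) with propanoic anhydride and i-Pr2NEt would acylate one of the two enantiotopic hydroxyls, giving the C4 mono-propanoate of the meso diol F1.
- Achiral VO(acac)2/t-BuOOH would then epoxidise only the alkene next to the remaining free hydroxyl, again syn and exo, to give the epoxy propanoate F2.
- K2CO3/MeOH at 0 °C removes the ester, and the route is rejoined at 13.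

**Step 7.** What may go wrong:
- loss of water from the monocyclic aldol by E1cB before the second ring closes
- (Z)→(E) isomerisation of the enals by reversible conjugate addition of bromide or amine
- incomplete exo/endo control

The fallback sets out from 10 and replaces the reversible direct aldol by a stepwise Mukaiyama aldol sequence.
- TMSOTf/Et3N at −78 °C would convert the methyl ketone (the enals have no enolisable hydrogen) into the trimethylsilyl enol ether F3.
- Catalytic TMSOTf at −78 °C would close the first ring with silyl transfer to the monocyclic β-silyloxy ketone F4. Its oxygen is capped and it sees no base.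
- A second silylation would give the cyclic silyl enol ether F5, and a second Lewis-acid closure the bicyclic bis-TMS ether F6.
- Citric acid in MeOH takes off the two secondary TMS groups in the presence of the tertiary TES ether and returns to 12.

**Step 10.** What may go wrong:
- quenching of the N-radical by the thiol before it cyclises
- 1,2-acyl shift of the C2 radical toward C9
- thiolate attack on the epoxide

The fallback sets out from 14 and comes back at 15. The N-radical is no longer made by catalytic photochemical PCET. It is made by stoichiometric single-electron oxidation of the anilide with IBX (THF/DMSO 10:1, 90 °C, sealed tube), the known thermal cyclisation of cyclohexenyl N-aryl carbamates to cis-fused oxazolidinones. THF is the hydrogen donor and neither thiol nor base is present. This fallback makes no new compound (F0).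

## Further compounds

F1 | step 8 | 6-exo-hydroxy-9-oxo-1-(triethylsilyloxy)bicyclo[3.3.1]nona-2,7-dien-4-exo-yl propanoate | C1=C[C@@]2(O[Si](CC)(CC)CC)C(=O)[C@H]([C@H](O)C=C2)[C@H]1OC(=O)CC
F2 | step 8 | 7,8-exo-epoxy-6-exo-hydroxy-9-oxo-1-(triethylsilyloxy)bicyclo[3.3.1]non-2-en-4-exo-yl propanoate | C1=C[C@@]2(O[Si](CC)(CC)CC)C(=O)[C@H]([C@H](O)[C@@H]3O[C@@H]32)[C@H]1OC(=O)CC
F3 | step 7 | trimethylsilyl enol ether of 10 | C=C(O[Si](C)(C)C)C(O[Si](CC)(CC)CC)(/C=C\C=O)/C=C\C=O
F4 | step 7 | monocyclic β-(trimethylsilyloxy) ketone, racemic, one enantiomer drawn | C1=C[C@](O[Si](CC)(CC)CC)(/C=C\C=O)C(=O)C[C@H]1O[Si](C)(C)C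
F5 | step 7 | cyclic trimethylsilyl enol ether of F4, racemic, one enantiomer drawn | C1=C[C@](O[Si](CC)(CC)CC)(/C=C\C=O)C(O[Si](C)(C)C)=C[C@H]1O[Si](C)(C)C
F6 | step 7 | meso bicyclic 4-exo,6-exo-bis(trimethylsilyl) ether of 12 | C1=C[C@@]2(O[Si](CC)(CC)CC)C(=O)[C@H]([C@H](O[Si](C)(C)C)C=C2)[C@H]1O[Si](C)(C)C
F0 | step 10 | none | none
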